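**Retrosynthetic overview** (chamigrane numbering: spiro carbon C6; ring B = C1–C6 with C2 = CHCl and C3 = CBr(CH3); ring A = C6–C11 with C7 = C(=CH2), C10 = CHBr, C11 = C(CH3)2)
1. The target comes from the trans-diaxial 2-chloro-3-ol (C3–OH to C3–Br with retention through a chloronium ion), which comes from the 2,3-epoxide of 10-bromo-β-chamigrene; the C7 methylene comes from a C7 ketone.
2. Ring B is closed in one operation that makes C1–C6 and C2–C3: photoredox decarboxylation of a C6 carboxylic acid, 6-endo radical addition to an acrylate on the C7 oxygen, reduction to the lactone enolate, and aldol closure on the C3 methyl ketone.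
3. The enabling feature is on ring A: a C6 carboxyl (radical precursor), a C6 3-oxobutyl arm (C5–C4–C3) and an acrylate ester (C1, C2) on the axial C7 oxygen cis to bromine. A six-membered lactone can only close cis, so C1 is forced onto the bromine face of C6; the carboxyl carbon and the tether carbonyl later leave as CO2.
4. Ring A comes from an enantiospecific bromonium cyclisation of an acyclic β-keto ester (C6–C11 bond); C10 is set by enantioselective bromochlorination of prenol.
5. Order of ring formation: ring A first, then the temporary δ-lactone and ring B together.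

Key step: step 9

Remark: in the names of 10–14 ring carbon C1 is the future spiro carbon C6 (C2 = C11, C3 = C10, C6 = C7). The C6 configuration drawn for 10–14 is the expected major one and is erased at the radical stage.

Step 1
Reactants: 1 allyl acetoacetate; 2 2-(2-bromoethyl)-2-methyl-1,3-dioxolane
Product: 3 allyl 2-acetyl-4-(2-methyl-1,3-dioxolan-2-yl)butanoate (racemic)
Conditions: NaH, NaI (cat.), THF/DMF, 0 to 60 °C
Reagents that add atoms: none
Why: Acetoacetic ester C-alkylation with the primary bromide installs the future C5–C4–C3 arm with the C3 ketone masked as a dioxolane, and the new centre is enolisable and of no consequence.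

Step 2
Reactants: 4 prenol (3-methylbut-2-en-1-ol)
Product: 5 (R)-2-bromo-3-chloro-3-methylbutan-1-ol
Conditions: NBS, ClTi(OiPr)3, chiral tridentate Schiff-base ligand (20 mol%, the enantiomer that gives the R product), hexanes, −20 °C
Reagents that add atoms: N-bromosuccinimide O=C1CCC(=O)N1Br; chlorotitanium triisopropoxide CC(C)O[Ti](Cl)(OC(C)C)OC(C)C
Why: Titanium-catalysed enantioselective bromochlorination of an allylic alcohol should open the bromiranium ion of titanium-bound prenol with chloride at the tertiary carbon, anti to bromine, which sets the future C10 centre as R.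

Step 3
Reactants: 5 (R)-2-bromo-3-chloro-3-methylbutan-1-ol
Product: 6 (R)-2-bromo-3-chloro-3-methylbutyl trifluoromethanesulfonate
Conditions: Tf2O, 2,6-lutidine, CH2Cl2, −78 °C
Reagents that add atoms: triflic anhydride O=S(=O)(OS(=O)(=O)C(F)(F)F)C(F)(F)F
Why: Sulfonylation of the primary alcohol gives an electrophile reactive enough for carbanion alkylation at −78 °C without touching the stereocentre.

Step 4
Reactants: 3 allyl 2-acetyl-4-(2-methyl-1,3-dioxolan-2-yl)butanoate; 6 (R)-2-bromo-3-chloro-3-methylbutyl trifluoromethanesulfonate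
Product: 8 allyl (6R)-6-bromo-7-chloro-7-methyl-2-[2-(2-methyl-1,3-dioxolan-2-yl)ethyl]-3-oxooctanoate (both C2 epimers), via dilithium dianion 7 (not isolated)
Conditions: LiN(iPr)2 (2.1 equiv), THF, −78 to 0 °C; then 6, −78 °C; AcOH quench
Reagents that add atoms: none
Why: γ-Alkylation of a β-keto ester dianion should occur at the more basic terminal carbanion of 7 by displacement of the primary triflate, leaving the bromochloride and its stereocentre untouched.

Step 5
Reactants: 8 allyl (6R)-6-bromo-7-chloro-7-methyl-2-[2-(2-methyl-1,3-dioxolan-2-yl)ethyl]-3-oxooctanoate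
Product: 10 allyl (1R,3R)-3-bromo-2,2-dimethyl-1-[2-(2-methyl-1,3-dioxolan-2-yl)ethyl]-6-oxocyclohexane-1-carboxylate, via bromonium chloride 9 (not isolated)
Conditions: (CF3)2CHOH (HFIP), 4 Å molecular sieves, 0 °C to rt
Reagents that add atoms: none
Why: Solvolytic loss of the tertiary chloride with anti bromine participation should give bromonium ion 9 without loss of configuration, and the hydrogen-bonded enol of the β-keto ester attacks its tertiary end at carbon through a chair with bromine equatorial (bromonium-initiated cation–olefin cyclisation), which closes ring A and places the ester equatorial and cis to bromine.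

Step 6
Reactants: 10 allyl (1R,3R)-3-bromo-2,2-dimethyl-1-[2-(2-methyl-1,3-dioxolan-2-yl)ethyl]-6-oxocyclohexane-1-carboxylate
Product: 11 allyl (1R,3R,6S)-3-bromo-6-hydroxy-2,2-dimethyl-1-[2-(2-methyl-1,3-dioxolan-2-yl)ethyl]cyclohexane-1-carboxylate
Conditions: LiBH(sBu)3 (L-Selectride), THF, −78 to −40 °C; AcOH quench
Reagents that add atoms: none
Why: In this hindered cyclohexanone the axial C11 methyl is syn-axial to the axial trajectory at C7, so the bulky borohydride should enter equatorially and give the axial C7 alcohol cis to bromine, which is the anchor the tether needs.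

Step 7
Reactants: 11 allyl (1R,3R,6S)-3-bromo-6-hydroxy-2,2-dimethyl-1-[2-(2-methyl-1,3-dioxolan-2-yl)ethyl]cyclohexane-1-carboxylate
Product: 12 allyl (1R,3R,6S)-6-(acryloyloxy)-3-bromo-2,2-dimethyl-1-[2-(2-methyl-1,3-dioxolan-2-yl)ethyl]cyclohexane-1-carboxylate
Conditions: acryloyl chloride, Et3N, DMAP (cat.), CH2Cl2, 0 °C
Reagents that add atoms: acryloyl chloride C=CC(Cl)=O
Why: DMAP-catalysed acylation of the secondary alcohol attaches the two-carbon unit (future C1 and C2) as a temporary ester tether without changing any stereocentre.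

Step 8
Reactants: 12 allyl (1R,3R,6S)-6-(acryloyloxy)-3-bromo-2,2-dimethyl-1-[2-(2-methyl-1,3-dioxolan-2-yl)ethyl]cyclohexane-1-carboxylate
Product: 14 (1R,3R,6S)-6-(acryloyloxy)-3-bromo-2,2-dimethyl-1-(3-oxobutyl)cyclohexane-1-carboxylic acid, via ketal acid 13 (not isolated)
Conditions: Pd(PPh3)4 (5 mol%), PhSiH3, CH2Cl2, rt; then 1 M HCl, THF, rt
Reagents that add atoms: water O
Why: Palladium-catalysed allyl transfer to a silane hydride donor (Tsuji–Trost-type deallylation) should free the acid without touching the acrylate, and the acidic aqueous stage hydrolyses the dioxolane to the methyl ketone.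

Step 9
Reactants: 14 (1R,3R,6S)-6-(acryloyloxy)-3-bromo-2,2-dimethyl-1-(3-oxobutyl)cyclohexane-1-carboxylic acid
Product: 17 tricyclic hydroxy lactone (10-bromo-3-hydroxy-3,11,11-trimethylspiro[5.5]undecane-2-carboxylic acid 2→7 δ-lactone; lactone cis-fused to ring A; OH cis to the lactone carbonyl), via tertiary radical 15 (not isolated), via lactone enolate 16 (not isolated)
Conditions: [Ir(dF(CF3)ppy)2(dtbbpy)]PF6 (2 mol%), K2HPO4, DMF (5 mM), 450 nm LEDs, 30 °C, degassed
Reagents that add atoms: none
Why: Proposed new method: the excited iridium photocatalyst oxidises the carboxylate of 14, CO2 is lost and the tertiary radical 15 at the future C6 adds to the terminal carbon of the acrylate held on the axial C7 oxygen (C1–C6 bond), after which the reduced photocatalyst turns the α-acyl radical into lactone enolate 16, which adds to the C3 methyl ketone (C2–C3 bond) and is trapped as the alkoxide; the closest known reaction types are the photoredox decarboxylative Giese addition and the radical conjugate addition–aldol (radical–polar crossover) annulation. The δ-lactone closes by 6-endo-trig radical addition and ring B by 6-(enolexo)-exo-trig aldol addition. The spiro centre C6 is controlled by the tether: a six-membered lactone on the axial C7–O bond can only be cis-fused, so C1 is delivered to the face of C6 that carries the C7 oxygen and the C10 bromine (the face an untethered reagent avoids because of the axial C11 methyl), and the 3-oxobutyl arm becomes axial. C2 is fixed by the bridge (its carbonyl must lie on the C7 side of ring B) and the C3 carbinol should form cis to that carbonyl through a potassium-bridged closed transition state; both centres are erased in step 11. The step needs 6-endo instead of 5-exo addition, which the polarity match between the nucleophilic tertiary radical and the acrylate β-carbon secures, and aldol closure before protonation of 16, which the proximity of the ketone, the aprotic medium and high dilution secure.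

Step 10
Reactants: 17 tricyclic hydroxy lactone
Product: 19 (10R)-10-bromo-3-hydroxy-3,11,11-trimethyl-7-oxospiro[5.5]undecane-2-carboxylic acid (carboxyl on the C7 side of ring B; OH cis to carboxyl), via lithium hydroxy carboxylate 18 (not isolated)
Conditions: LiOH, THF/H2O, 0 °C to rt; then RuCl3 (cat.), NaIO4, MeCN/H2O (pH 7 buffer), 0 °C; then 1 M HCl to pH 3
Reagents that add atoms: lithium hydroxide [Li+].[OH-]
Why: Saponification opens the δ-lactone to carboxylate 18 and ruthenium tetroxide made in situ should oxidise the freed secondary C7 alcohol to the ketone before acidification, which prevents relactonisation while the tertiary alcohol and the alkyl bromide stay inert.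

Step 11
Reactants: 19 (10R)-10-bromo-3-hydroxy-3,11,11-trimethyl-7-oxospiro[5.5]undecane-2-carboxylic acid
Product: 21 (6R,10R)-10-bromo-3,11,11-trimethylspiro[5.5]undec-2-en-7-one, via β-lactone 20 (not isolated)
Conditions: PhSO2Cl, pyridine, 0 °C; then 2,4,6-collidine, 140 °C
Reagents that add atoms: none
Why: Carboxyl activation should close the cis β-hydroxy acid to β-lactone 20, whose thermal cycloreversion expels CO2 and gives the C2=C3 alkene regiospecifically (β-lactone decarboxylation), which removes the tether carbon and erases the C2 and C3 centres.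

Step 12
Reactants: 21 (6R,10R)-10-bromo-3,11,11-trimethylspiro[5.5]undec-2-en-7-one
Product: 22 (6S,10R)-10-bromo-3,11,11-trimethyl-7-methylidenespiro[5.5]undec-2-ene (10-bromo-β-chamigrene)
Conditions: Zn, CH2Br2, TiCl4, THF/CH2Cl2, 0 °C to rt
Reagents that add atoms: dibromomethane BrCBr
Why: Takai–Lombardo methylenation uses a non-basic titanium–zinc methylene reagent that should convert the hindered, enolisable C7 ketone into the exocyclic alkene without enolisation or attack on the secondary bromide.

Step 13
Reactants: 22 (6S,10R)-10-bromo-3,11,11-trimethyl-7-methylidenespiro[5.5]undec-2-ene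
Product: 23 2,3-epoxide of 22 (oxygen on the ring B face syn to C11)
Conditions: mCPBA, NaHCO3, CH2Cl2, 0 °C
Reagents that add atoms: 3-chloroperbenzoic acid OOC(=O)c1cccc(Cl)c1
Why: Prilezhaev epoxidation should be chemoselective for the trisubstituted ring B alkene over the hindered 1,1-disubstituted one and should occur on the ring B face away from the axial C7 substituent of the spiro centre (C11 prefers the equatorial position).

Step 14
Reactants: 23 2,3-epoxide of 22
Product: 24 (2R,3R,6S,10R)-10-bromo-2-chloro-3,11,11-trimethyl-7-methylidenespiro[5.5]undecan-3-ol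
Conditions: LiCl, AcOH, THF, rt
Reagents that add atoms: lithium chloride [Li+].[Cl-]
Why: Chloride should open the epoxide by SN2 attack at the secondary C2 with inversion, which is also the trans-diaxial (Fürst–Plattner) mode in the chair with C11 equatorial, setting C2 as R and leaving the tertiary C3 alcohol axial and anti to chlorine.

Step 15
Reactants: 24 (2R,3R,6S,10R)-10-bromo-2-chloro-3,11,11-trimethyl-7-methylidenespiro[5.5]undecan-3-ol
Product: 26 (2R,3R,6S,10R)-3,10-dibromo-2-chloro-3,11,11-trimethyl-7-methylidenespiro[5.5]undecane (target), via chloronium bromide 25 (not isolated)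
Conditions: TMSBr, 2,6-di-tert-butylpyridine, CH2Cl2, −40 to 0 °C
Reagents that add atoms: bromotrimethylsilane C[Si](C)(C)Br
Why: Silylative ionisation of the tertiary alcohol is assisted by the anti-periplanar axial chlorine (chloronium ion 25) and bromide should open the bridged ion at the tertiary carbon from the face opposite to chlorine, so C3 is brominated with overall retention (SN1 substitution with neighbouring-group participation) while the hindered base keeps HBr away from the exocyclic alkene.

**Compound list**
1 | allyl acetoacetate | CC(=O)CC(=O)OCC=C | starting material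
2 | 2-(2-bromoethyl)-2-methyl-1,3-dioxolane | CC1(CCBr)OCCO1 | starting material
3 | allyl 2-acetyl-4-(2-methyl-1,3-dioxolan-2-yl)butanoate (racemic) | CC(=O)C(CCC1(C)OCCO1)C(=O)OCC=C | intermediate
4 | prenol (3-methylbut-2-en-1-ol) | CC(C)=CCO | starting material
5 | (R)-2-bromo-3-chloro-3-methylbutan-1-ol | OC[C@@H](Br)C(C)(C)Cl | intermediate
6 | (R)-2-bromo-3-chloro-3-methylbutyl trifluoromethanesulfonate | O=S(=O)(OC[C@@H](Br)C(C)(C)Cl)C(F)(F)F | intermediate
7 | dilithium dianion of 3 | [Li+].[Li+].[CH2-]C(=O)[C-](CCC1(C)OCCO1)C(=O)OCC=C | intermediate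
8 | allyl (6R)-6-bromo-7-chloro-7-methyl-2-[2-(2-methyl-1,3-dioxolan-2-yl)ethyl]-3-oxooctanoate (both C2 epimers) | C=CCOC(=O)C(CCC1(C)OCCO1)C(=O)CC[C@@H](Br)C(C)(C)Cl | intermediate
9 | bromonium chloride from 8 (2,2-dimethylbromiranium ion, configuration of the CH carbon retained) | C=CCOC(=O)C(CCC1(C)OCCO1)C(=O)CC[C@H]1[Br+]C1(C)C.[Cl-] | intermediate
10 | allyl (1R,3R)-3-bromo-2,2-dimethyl-1-[2-(2-methyl-1,3-dioxolan-2-yl)ethyl]-6-oxocyclohexane-1-carboxylate | O=C1CC[C@@H](Br)C(C)(C)[C@@]1(CCC2(C)OCCO2)C(=O)OCC=C | intermediate
11 | allyl (1R,3R,6S)-3-bromo-6-hydroxy-2,2-dimethyl-1-[2-(2-methyl-1,3-dioxolan-2-yl)ethyl]cyclohexane-1-carboxylate | O[C@H]1CC[C@@H](Br)C(C)(C)[C@@]1(CCC2(C)OCCO2)C(=O)OCC=C | intermediate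
12 | allyl (1R,3R,6S)-6-(acryloyloxy)-3-bromo-2,2-dimethyl-1-[2-(2-methyl-1,3-dioxolan-2-yl)ethyl]cyclohexane-1-carboxylate | C=CC(=O)O[C@H]1CC[C@@H](Br)C(C)(C)[C@@]1(CCC2(C)OCCO2)C(=O)OCC=C | intermediate
13 | ketal acid: (1R,3R,6S)-6-(acryloyloxy)-3-bromo-2,2-dimethyl-1-[2-(2-methyl-1,3-dioxolan-2-yl)ethyl]cyclohexane-1-carboxylic acid | C=CC(=O)O[C@H]1CC[C@@H](Br)C(C)(C)[C@@]1(CCC2(C)OCCO2)C(O)=O | intermediate
14 | (1R,3R,6S)-6-(acryloyloxy)-3-bromo-2,2-dimethyl-1-(3-oxobutyl)cyclohexane-1-carboxylic acid | C=CC(=O)O[C@H]1CC[C@@H](Br)C(C)(C)[C@@]1(CCC(C)=O)C(O)=O | intermediate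
15 | tertiary radical at the future C6 (acrylate on the neighbouring carbon, cis to bromine) | C=CC(=O)O[C@H]1CC[C@@H](Br)C(C)(C)[C]1CCC(C)=O | intermediate
16 | potassium enolate of the cis-fused δ-lactone (3-oxobutyl arm on C6, trans to the lactone oxygen) | [K+].[O-]C1=CC[C@@]2(CCC(C)=O)[C@@H](O1)CC[C@@H](Br)C2(C)C | intermediate
17 | tricyclic hydroxy lactone (10-bromo-3-hydroxy-3,11,11-trimethylspiro[5.5]undecane-2-carboxylic acid 2→7 lactone; C1 and the C7 oxygen cis to bromine; OH cis to the lactone carbonyl) | O=C1O[C@H]2CC[C@@H](Br)C(C)(C)[C@@]23C[C@@H]1[C@@](C)(O)CC3 | intermediate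
18 | lithium hydroxy carboxylate (ring-opened 17) | [Li+].O[C@H]1CC[C@@H](Br)C(C)(C)[C@@]12C[C@@H](C([O-])=O)[C@@](C)(O)CC2 | intermediate
19 | (10R)-10-bromo-3-hydroxy-3,11,11-trimethyl-7-oxospiro[5.5]undecane-2-carboxylic acid (carboxyl on the C7 side of ring B; OH cis to carboxyl) | O=C1CC[C@@H](Br)C(C)(C)[C@@]12C[C@@H](C(O)=O)[C@@](C)(O)CC2 | intermediate
20 | β-lactone of 19 (C2 carbonyl to C3 oxygen, cis-fused to ring B) | O=C1CC[C@@H](Br)C(C)(C)[C@@]12C[C@H]3C(=O)O[C@@]3(C)CC2 | intermediate
21 | (6R,10R)-10-bromo-3,11,11-trimethylspiro[5.5]undec-2-en-7-one | O=C1CC[C@@H](Br)C(C)(C)[C@@]12CC=C(C)CC2 | intermediate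
22 | (6S,10R)-10-bromo-3,11,11-trimethyl-7-methylidenespiro[5.5]undec-2-ene (10-bromo-β-chamigrene) | C=C1CC[C@@H](Br)C(C)(C)[C@@]12CC=C(C)CC2 | intermediate
23 | 2,3-epoxide of 22 (oxygen syn to C11 on ring B) | C=C1CC[C@@H](Br)C(C)(C)[C@@]12C[C@@H]3O[C@]3(C)CC2 | intermediate
24 | (2R,3R,6S,10R)-10-bromo-2-chloro-3,11,11-trimethyl-7-methylidenespiro[5.5]undecan-3-ol | C=C1CC[C@@H](Br)C(C)(C)[C@@]12C[C@@H](Cl)[C@](C)(O)CC2 | intermediate
25 | chloronium bromide from 24 (chlorine bridging C2 and C3 on the face syn to C7) | C=C1CC[C@@H](Br)C(C)(C)[C@@]12C[C@H]3[Cl+][C@@]3(C)CC2.[Br-] | intermediate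
26 | (2R,3R,6S,10R)-3,10-dibromo-2-chloro-3,11,11-trimethyl-7-methylidenespiro[5.5]undecane | C=C1CC[C@@H](Br)C(C)(C)[C@]12CC[C@@](C)(Br)[C@H](Cl)C2 | target

Total steps: 15. Longest linear sequence: 14 steps (4 to 26, steps 2–15).

**Steps most likely to fail**

Step 9 (proposed method). The tertiary radical may be quenched before it cyclises, or may close on the other face through a trans-fused lactone. The enolate may also be protonated before the aldol closure, which would stop at the simple cyclised lactone. The fallback sets out from 14, makes the same two bonds in separate, known operations, and comes back at 17. The acid is converted (oxalyl chloride, then the sodium salt of N-hydroxypyridine-2-thione) into Barton ester F1. Visible-light photolysis in benzene brings about decarboxylation, 6-endo radical cyclisation on the tethered acrylate and thiopyridyl group transfer (Barton decarboxylative radical addition, a chain process without a reduction step), which should give the cis-fused α-(pyridin-2-ylthio) δ-lactone F2. Oxidation to the sulfoxide (mCPBA, −78 °C) and thermal syn-elimination give the α,β-unsaturated δ-lactone F3. Copper hydride ([(Ph3P)CuH]6, toluene, 0 °C) then effects an intramolecular reductive aldol cyclisation: conjugate hydride delivery generates the C2 enolate regiospecifically and closes ring B on the methyl ketone.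

Step 5. Oxygen attack of the β-keto ester on the bromonium ion (enol-ether formation) may not revert to the carbon-cyclised product, and the HCl set free may cleave the dioxolane. The fallback sets out from 8 and comes back at 10. TBSOTf/Et3N converts 8 into its tert-butyldimethylsilyl enol ether F4. AgBF4 with 2,6-di-tert-butylpyridine in CH2Cl2 at −78 °C then abstracts the tertiary chloride with bromine participation under aprotic conditions. The same bromonium ion is captured at carbon only by the silyl enol ether, and loss of the silyl group gives the ring A ketone.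

Step 14. The epoxide may open at the tertiary C3 (ionisation-type opening) or rearrange instead of undergoing SN2 opening at C2. The fallback sets out from 22 and comes back at 24. Dihydroxylation (OsO4 cat., N-methylmorpholine N-oxide) of the trisubstituted alkene on the same face gives diol F5. 1,1'-Sulfonyldiimidazole/NaH closes it to cyclic sulfate F6. LiCl in DMF opens the cyclic sulfate by SN2 attack at the secondary C2 only, leaving the tertiary C3–O bond intact, to give chloro sulfate salt F7. Dilute H2SO4 in THF/H2O hydrolyses the sulfate monoester to the chlorohydrin.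

Further compounds
F1 | step 9 | Barton ester of 14 (2-thioxopyridin-1(2H)-yl ester) | C=CC(=O)O[C@H]1CC[C@@H](Br)C(C)(C)[C@@]1(CCC(C)=O)C(=O)ON1C=CC=CC1=S
F2 | step 9 | cis-fused α-(pyridin-2-ylthio) δ-lactone (epimers at the sulfur-bearing carbon) | O=C1O[C@H]2CC[C@@H](Br)C(C)(C)[C@@]2(CCC(C)=O)CC1Sc1ccccn1
F3 | step 9 | cis-fused α,β-unsaturated δ-lactone | O=C1O[C@H]2CC[C@@H](Br)C(C)(C)[C@@]2(CCC(C)=O)C=C1
F4 | step 5 | tert-butyldimethylsilyl enol ether of 8 (E/Z mixture) | C=CCOC(=O)C(CCC1(C)OCCO1)=C(O[Si](C)(C)C(C)(C)C)CC[C@@H](Br)C(C)(C)Cl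
F5 | step 14 | 2,3-diol of 22 (both hydroxyls syn to C11) | C=C1CC[C@@H](Br)C(C)(C)[C@@]12C[C@H](O)[C@](C)(O)CC2
F6 | step 14 | 2,3-cyclic sulfate of F5 | C=C1CC[C@@H](Br)C(C)(C)[C@@]12C[C@@H]3OS(=O)(=O)O[C@]3(C)CC2
F7 | step 14 | lithium (2R)-2-chloro-3-sulfate monoester | [Li+].C=C1CC[C@@H](Br)C(C)(C)[C@@]12C[C@@H](Cl)[C@](C)(OS(=O)(=O)[O-])CC2
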